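**Plan**

1. The side chain is numbered C1 (OCH2) to C8 (=CH2). The retrosynthesis cuts first C4–C3 (the CH2 next to the carbinol and the methyl-bearing alkene carbon), then the aryl O–C1 ether bond, then C6–C7 (carbinol CH2 and isopropenyl).
2. The enabling feature is the homoallylic alcohol array O–C5–C4–C3(Me)=C2. C5–O with C4 is an opened terminal oxirane, that is, a latent β-hydroxyalkyl radical at C4, and C3 is an sp2 carbon that can carry a triflate. C4–C5–C6 are the three carbons of epichlorohydrin.
3. Forward: ethyl acetoacetate → E-enol triflate → allylic alcohol → 4-O-ether of 2,4,6-trihydroxybenzophenone; (S)-epichlorohydrin → isopropenyl adduct → oxirane. The two halves are joined last by a nickel/iodide reductive coupling that forms C4–C3, unveils the carbinol and needs no protecting group.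
4. No ring is formed. The two benzene rings are bought as the benzophenone, and the oxirane is a temporary ring that the key step opens.
5. Stereochemistry: C5 (S) is the stereocentre of (S)-epichlorohydrin, whose C–O bond is never broken. The 2E alkene is set by E-selective enol triflation and kept by a stereoretentive coupling.

Key step: step 6

Assumption: 2,4,6-trihydroxybenzophenone, (S)-epichlorohydrin and isopropenylmagnesium bromide (THF solution) are taken as purchasable.

**Route**

Step 1
Reactants: 1 ethyl acetoacetate (ethyl 3-oxobutanoate)
Product: 2 ethyl (2E)-3-{[(trifluoromethyl)sulfonyl]oxy}but-2-enoate (triflate trans to the ester)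
Conditions: Tf2O, 25% aq. Me4NOH, hexanes, 5 °C → rt
Reagents that add atoms: trifluoromethanesulfonic anhydride, O=S(=O)(OS(=O)(=O)C(F)(F)F)C(F)(F)F
Why: Biphasic Schotten–Baumann-type enol triflation of a β-keto ester; the non-chelated tetramethylammonium enolate prefers the extended geometry with its two oxygens apart, so O-sulfonylation should place the triflate trans to the ester (E), whereas a chelating lithium base would give Z.

Step 2
Reactants: 2 ethyl (2E)-3-{[(trifluoromethyl)sulfonyl]oxy}but-2-enoate
Product: 3 (2E)-4-hydroxybut-2-en-2-yl trifluoromethanesulfonate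
Conditions: DIBAL-H (2.2 equiv), CH2Cl2, −78 °C; aq. Rochelle salt
Reagents that add atoms: none
Why: 1,2-Reduction of an α,β-unsaturated ester to the allylic alcohol with DIBAL-H at low temperature, under which the enol triflate and the alkene geometry should stay untouched.

Step 3
Reactants: 3 (2E)-4-hydroxybut-2-en-2-yl trifluoromethanesulfonate, 4 2,4,6-trihydroxybenzophenone [phenyl(2,4,6-trihydroxyphenyl)methanone]
Product: 5 (2E)-4-(4-benzoyl-3,5-dihydroxyphenoxy)but-2-en-2-yl trifluoromethanesulfonate
Conditions: PPh3, DIAD, THF, 0 °C → rt (4 in slight excess)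
Reagents that add atoms: none
Why: Mitsunobu etherification; the 4-OH, para to the carbonyl and not held in an O–H···O=C hydrogen bond like the 2- and 6-OH, is the most acidic phenol and should alone attack the primary allylic alkoxyphosphonium ion by SN2.

Step 4
Reactants: 6 (S)-epichlorohydrin [(2S)-2-(chloromethyl)oxirane], 7 isopropenylmagnesium bromide (prop-1-en-2-ylmagnesium bromide, THF solution)
Product: 8 (2S)-1-chloro-4-methylpent-4-en-2-ol
Conditions: CuI (10 mol%), THF, −40 → −20 °C; aq. NH4Cl
Reagents that add atoms: none
Why: Copper-catalysed Grignard opening of the epoxide at its unsubstituted carbon (SN2), which leaves the C–Cl bond and the C–O bond of the stereocentre intact, so the (S) centre of 6 is carried over unchanged.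

Step 5
Reactants: 8 (2S)-1-chloro-4-methylpent-4-en-2-ol
Product: 9 (2S)-2-(2-methylprop-2-en-1-yl)oxirane
Conditions: powdered NaOH, Et2O, rt; careful distillation
Reagents that add atoms: none
Why: Intramolecular Williamson ether synthesis (closure of the chlorohydrin alkoxide on CH2Cl); the stereogenic C–O bond is not touched, so the configuration is retained.

Step 6
Reactants: 5 (2E)-4-(4-benzoyl-3,5-dihydroxyphenoxy)but-2-en-2-yl trifluoromethanesulfonate, 9 (2S)-2-(2-methylprop-2-en-1-yl)oxirane (1.5 equiv)
Product: 11 (2,6-dihydroxy-4-{[(2E,5S)-5-hydroxy-3,7-dimethylocta-2,7-dien-1-yl]oxy}phenyl)(phenyl)methanone, via (2S)-1-iodo-4-methylpent-4-en-2-ol 10 (not isolated)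
Conditions: NiCl2·glyme (10 mol%), 2,2'-bipyridine (10 mol%), NaI (25 mol%), Et3N·HCl (1 equiv), Zn dust (2 equiv), DMPU, rt
Reagents that add atoms: none
Why: Et3N·HCl and iodide open the monosubstituted oxirane at its CH2 to the iodohydrin 10, (bpy)Ni(0) adds oxidatively to the alkenyl C–OTf bond of 5 with retention, a nickel(I) species abstracts iodine from 10 to give the primary β-hydroxyalkyl radical at C4, and radical capture followed by reductive elimination forms the C4–C3 bond while zinc returns nickel to its low-valent state. The closest known reaction type is the nickel/iodide co-catalysed reductive cross-electrophile coupling of terminal epoxides with aryl and alkenyl halides or triflates, which gives the linear alcohol. No ring is closed. No stereocentre is created: C5 keeps the (S) configuration of 9 because its C–O bond is never broken and the radical sits on the neighbouring CH2, and the E geometry is that of the alkenyl triflate. The step needs opening at the terminal carbon (secured by SN2 attack of iodide on the unhindered CH2), cross-coupling over homocoupling (secured by the different activation of the two partners, two-electron oxidative addition against halogen-atom abstraction) and reaction at C–OTf in preference to the allylic C–O bond and the diaryl ketone (secured by the much faster oxidative addition of the triflate and by the mild reductant). The C4 radical could only close a four-membered ring or close 5-endo on the 1,1-disubstituted alkene, so the methallyl group should survive.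

**Compound list**

1 | ethyl acetoacetate | CCOC(=O)CC(C)=O | starting material
2 | ethyl (2E)-3-{[(trifluoromethyl)sulfonyl]oxy}but-2-enoate | CCOC(=O)/C=C(\C)OS(=O)(=O)C(F)(F)F | intermediate
3 | (2E)-4-hydroxybut-2-en-2-yl trifluoromethanesulfonate | OC/C=C(\C)OS(=O)(=O)C(F)(F)F | intermediate
4 | 2,4,6-trihydroxybenzophenone | O=C(c1ccccc1)c1c(O)cc(O)cc1O | starting material
5 | (2E)-4-(4-benzoyl-3,5-dihydroxyphenoxy)but-2-en-2-yl trifluoromethanesulfonate | O=C(c1ccccc1)c1c(O)cc(OC/C=C(\C)OS(=O)(=O)C(F)(F)F)cc1O | intermediate
6 | (S)-epichlorohydrin | ClC[C@@H]1CO1 | starting material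
7 | isopropenylmagnesium bromide | C=C(C)[Mg]Br | starting material
8 | (2S)-1-chloro-4-methylpent-4-en-2-ol | C=C(C)C[C@H](O)CCl | intermediate
9 | (2S)-2-(2-methylprop-2-en-1-yl)oxirane | C=C(C)C[C@H]1CO1 | intermediate
10 | (2S)-1-iodo-4-methylpent-4-en-2-ol | C=C(C)C[C@H](O)CI | intermediate (not isolated)
11 | (2,6-dihydroxy-4-{[(2E,5S)-5-hydroxy-3,7-dimethylocta-2,7-dien-1-yl]oxy}phenyl)(phenyl)methanone | C=C(C)C[C@H](O)C/C(C)=C/COc1cc(O)c(C(=O)c2ccccc2)c(O)c1 | target

**Count**

Total steps: 6. Longest linear sequence: 4 steps (steps 1, 2, 3, 6); the oxirane branch has 3 (steps 4, 5, 6).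

**Steps most likely to fail, with fallbacks**

Step 6. Nickel may be tied up by the chelating 2-hydroxyaryl ketone, the alkenyl triflate may dimerise reductively, or nickel may insert into the allylic C–O bond instead of C–OTf. The fallback sets out from 9 and comes back at 11; it makes the same C4–C3 bond with an alkynyl anion and attaches the arene last. Oxirane 9 is opened at CH2 by the lithium acetylide of tert-butyldimethyl(prop-2-yn-1-yloxy)silane (n-BuLi, BF3·OEt2, THF, −78 °C) to give (5S)-1-[(tert-butyldimethylsilyl)oxy]-7-methyloct-7-en-2-yn-5-ol F1. TBAF removes the silyl group to give (5S)-7-methyloct-7-en-2-yne-1,5-diol F2. Red-Al (THF, 0 °C; trans-hydroalumination directed by the propargylic alkoxide, aluminium on C3) followed by I2 should give (2Z,5S)-3-iodo-7-methylocta-2,7-diene-1,5-diol F3. Me2CuLi (Et2O, 0 °C) should replace iodine by methyl with retention to give (2E,5S)-3,7-dimethylocta-2,7-diene-1,5-diol F4. Mitsunobu etherification of the primary allylic hydroxyl of F4 with 4 (PPh3, DIAD, THF) then gives 11.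

Step 3. Etherification may occur at an ortho hydroxyl or twice, or the redox condensation may be sluggish. The fallback sets out from 3 and comes back at 5. Appel bromination of 3 (CBr4, PPh3, CH2Cl2, 0 °C) gives (2E)-4-bromobut-2-en-2-yl trifluoromethanesulfonate F5. SN2 alkylation of the mono-potassium salt of 4 (K2CO3 1 equiv, acetone, rt), in which only the most acidic 4-OH is ionised, then gives 5.

Step 2. Conjugate hydride addition with loss of triflate, or S–O cleavage of the enol triflate, may compete with ester reduction. The fallback sets out from 2 and comes back at 11; the order of events is changed so that no hydride meets the enol triflate. Compound 2 is coupled with 9 under the nickel/iodide conditions of step 6 to give ethyl (2E,5S)-5-hydroxy-3,7-dimethylocta-2,7-dienoate F6. DIBAL-H reduces the ester to (2E,5S)-3,7-dimethylocta-2,7-diene-1,5-diol F4, which is joined to 4 by Mitsunobu etherification at its primary allylic hydroxyl to give 11.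

**Further compounds**

F1 | step 6 | (5S)-1-[(tert-butyldimethylsilyl)oxy]-7-methyloct-7-en-2-yn-5-ol | C=C(C)C[C@H](O)CC#CCO[Si](C)(C)C(C)(C)C
F2 | step 6 | (5S)-7-methyloct-7-en-2-yne-1,5-diol | C=C(C)C[C@H](O)CC#CCO
F3 | step 6 | (2Z,5S)-3-iodo-7-methylocta-2,7-diene-1,5-diol | C=C(C)C[C@H](O)C/C(I)=C/CO
F4 | step 6 | (2E,5S)-3,7-dimethylocta-2,7-diene-1,5-diol | C=C(C)C[C@H](O)C/C(C)=C/CO
F5 | step 3 | (2E)-4-bromobut-2-en-2-yl trifluoromethanesulfonate | BrC/C=C(\C)OS(=O)(=O)C(F)(F)F
F6 | step 2 | ethyl (2E,5S)-5-hydroxy-3,7-dimethylocta-2,7-dienoate | C=C(C)C[C@H](O)C/C(C)=C/C(=O)OCC
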